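**Strategy.** The route builds the para-disubstituted B ring of the genkwanin half instead of forging the crowded diaryl ether. In that ring C1' carries chromone C2 and C4' carries the oxygen bound to C8'' of the apigenin half. A 2-aryloxybutadiene that already holds the C8''–O bond is combined with a 2-ethynylchromone in a para-selective [4+2] cycloaddition, which creates C1'–C2' and C5'–C6' and closes the ring in one operation. The diene is tri-O-benzyl-8-(buta-1,3-dien-2-yloxy)apigenin, made by allylic etherification and elimination. The dienophile is 2-ethynyl-5-hydroxy-7-methoxychromone, whose free 5-OH allows chelate activation. Aromatisation and hydrogenolysis finish the synthesis.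

Key step: step 8

Remark: 6, 10 and 11 are taken as catalogue chemicals; the ether-bearing carbon of 7 and 8 is formed racemic and is erased in step 5, so it carries no configuration, and the target has no stereocentre.

**Step 1**
Reactants: 1 apigenin
Product: 2 5,7-bis(benzyloxy)-2-[4-(benzyloxy)phenyl]-4H-chromen-4-one
Conditions: BnBr (4 equiv), K2CO3, TBAI (cat.), DMF, 80 °C
Reagents that add atoms: benzyl bromide, BrCc1ccccc1
Why: Williamson O-benzylation, in which the 7- and 4'-phenoxides react readily and the hydrogen-bonded 5-OH follows under forcing conditions, so that the capped 5-oxygen can steer the next substitution to C8.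

**Step 2**
Reactants: 2 5,7-bis(benzyloxy)-2-[4-(benzyloxy)phenyl]-4H-chromen-4-one
Product: 3 5,7-bis(benzyloxy)-2-[4-(benzyloxy)phenyl]-8-iodo-4H-chromen-4-one
Conditions: NIS (1.05 equiv), TFA (cat.), MeCN–CH2Cl2, 0 °C → rt, dark
Reagents that add atoms: N-iodosuccinimide, O=C1CCC(=O)N1I
Why: Electrophilic aromatic iodination of the trioxygenated A ring, which in 5,7-di-O-alkylflavones should go to C8 because that carbon is para to O5, ortho to O7 and flanked by only one benzyloxy group, whereas C6 lies between two.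

**Step 3**
Reactants: 3 5,7-bis(benzyloxy)-2-[4-(benzyloxy)phenyl]-8-iodo-4H-chromen-4-one
Product: 5 5,7-bis(benzyloxy)-2-[4-(benzyloxy)phenyl]-8-hydroxy-4H-chromen-4-one, via pinacol boronate 4 (not isolated)
Conditions: B2pin2, PdCl2(dppf) (5 mol%), KOAc, dioxane, 90 °C; then 30% H2O2, 1 M NaOH, THF, 0 °C
Reagents that add atoms: hydrogen peroxide, OO
Why: Miyaura borylation of the aryl iodide followed by peroxide oxidation of the C–B bond (boron-to-oxygen 1,2-shift) is a standard iodide-to-phenol sequence, and short cold contact with basic peroxide should leave the flavone and the benzyl ethers intact.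

**Step 4**
Reactants: 5 5,7-bis(benzyloxy)-2-[4-(benzyloxy)phenyl]-8-hydroxy-4H-chromen-4-one; 6 2-vinyloxirane
Product: 7 rac-5,7-bis(benzyloxy)-2-[4-(benzyloxy)phenyl]-8-[(1-hydroxybut-3-en-2-yl)oxy]-4H-chromen-4-one
Conditions: Pd2(dba)3·CHCl3 (2 mol%), (±)-DACH-phenyl Trost ligand (6 mol%), CH2Cl2, rt
Reagents that add atoms: none
Why: Tsuji–Trost allylic etherification with a vinyl epoxide, in which the alkoxide of the zwitterionic π-allylpalladium species deprotonates the phenol and hydrogen-bonded delivery sends the phenoxide to the internal allyl carbon to give the branched ether; the new ether-bearing centre forms as a racemate (racemic ligand and epoxide) and is removed in step 5.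

**Step 5**
Reactants: 7 rac-5,7-bis(benzyloxy)-2-[4-(benzyloxy)phenyl]-8-[(1-hydroxybut-3-en-2-yl)oxy]-4H-chromen-4-one
Product: 9 5,7-bis(benzyloxy)-2-[4-(benzyloxy)phenyl]-8-(buta-1,3-dien-2-yloxy)-4H-chromen-4-one, via tosylate 8 (not isolated)
Conditions: TsCl, Et3N, Me3N·HCl (cat.), THF, 0 °C; then KOtBu (3 equiv), 0 °C → rt
Reagents that add atoms: none
Why: Sulfonylation of the primary alcohol and E2 elimination, where the only β-hydrogen is the allylic, oxygen-bearing C–H, so tert-butoxide can give nothing but the 2-aryloxy-1,3-diene, and the basic medium protects the enol ether (the chromone carbonyl is never exposed to a carbonyl-olefinating reagent).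

**Step 6**
Reactants: 10 1-(2,6-dihydroxy-4-methoxyphenyl)ethan-1-one; 11 ethyl 2,2-diethoxyacetate
Product: 14 5-hydroxy-7-methoxy-4-oxo-4H-chromene-2-carbaldehyde, via diketone 12 (not isolated), via diethyl acetal 13 (not isolated)
Conditions: LiHMDS (4.5 equiv), THF, −78 °C → rt; then AcOH–2 M HCl, 80 °C
Reagents that add atoms: water, O
Why: Crossed Claisen condensation of the acetophenone polyanion with an α,α-dialkoxy ester, then acid-catalysed cyclodehydration of the o-hydroxyaryl 1,3-diketone to the chromone (either hydroxyl of the symmetric ring gives the same product) and acetal hydrolysis to the aldehyde.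

**Step 7**
Reactants: 14 5-hydroxy-7-methoxy-4-oxo-4H-chromene-2-carbaldehyde
Product: 15 2-ethynyl-5-hydroxy-7-methoxy-4H-chromen-4-one
Conditions: Ohira–Bestmann reagent (1.3 equiv), K2CO3 (3 equiv), MeOH, 0 °C → rt
Reagents that add atoms: dimethyl (1-diazo-2-oxopropyl)phosphonate, CC(=O)C(=[N+]=[N-])P(=O)(OC)OC
Why: Seyferth–Gilbert homologation in the Ohira–Bestmann variant, in which the diazomethylphosphonate anion adds to the non-enolisable aldehyde and Horner–Wadsworth–Emmons-type collapse, loss of N2 and a 1,2-hydrogen shift give the terminal alkyne, while the 5-phenoxide formed under these conditions deactivates the pyrone ring towards methoxide.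

**Step 8**
Reactants: 9 5,7-bis(benzyloxy)-2-[4-(benzyloxy)phenyl]-8-(buta-1,3-dien-2-yloxy)-4H-chromen-4-one; 15 2-ethynyl-5-hydroxy-7-methoxy-4H-chromen-4-one
Product: 18 5,7-bis(benzyloxy)-2-[4-(benzyloxy)phenyl]-8-{[4-(5-hydroxy-7-methoxy-4-oxo-4H-chromen-2-yl)cyclohexa-1,4-dien-1-yl]oxy}-4H-chromen-4-one, via aluminium chelate 16 (not isolated), via chelated cycloadduct 17 (not isolated)
Conditions: 15 (1.5 equiv), Me2AlCl (1.5 equiv), CH2Cl2, −78 °C; then 9 (1 equiv), −40 °C → rt; aq. Rochelle salt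
Reagents that add atoms: none
Why: Me2AlCl should turn the 5-OH into a chloro(methyl)aluminium phenoxide that chelates the C4 carbonyl, which makes the alkyne terminus a strongly electrophilic vinylogous acceptor, binds the Lewis acid to the dienophile and scavenges stray protic acid that would destroy the enol-ether diene. The aryloxy diene then adds in a normal-electron-demand [4+2] cycloaddition, concerted but asynchronous (a Michael-then-cyclise limit would end in the same ring); the closest known type is the Diels–Alder reaction of 2-alkoxy- and 2-silyloxybutadienes with ynones and propiolates. The one new ring, the six-membered carbocycle that becomes the B ring, is closed by the cycloaddition itself through the two new bonds C1'–C2' and C5'–C6' and emerges as a 1,4-cyclohexadiene. No stereocentre is created. The step needs para and not meta orientation, which the substrate secures because the largest HOMO coefficient of the diene sits on the CH2 attached to the aryloxy carbon and pairs with the terminal alkyne carbon (largest LUMO coefficient), placing chromone C2 and the ether oxygen 1,4, a bias that chelation strengthens. The alkyne should react in preference to the chromone C2=C3 bond, which is donor-substituted and fully embedded in the ring.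

**Step 9**
Reactants: 18 5,7-bis(benzyloxy)-2-[4-(benzyloxy)phenyl]-8-{[4-(5-hydroxy-7-methoxy-4-oxo-4H-chromen-2-yl)cyclohexa-1,4-dien-1-yl]oxy}-4H-chromen-4-one
Product: 19 5,7-bis(benzyloxy)-2-[4-(benzyloxy)phenyl]-8-[4-(5-hydroxy-7-methoxy-4-oxo-4H-chromen-2-yl)phenoxy]-4H-chromen-4-one
Conditions: DDQ (1.2 equiv), PhMe, 0 °C → rt, dark
Reagents that add atoms: none
Why: Oxidative aromatisation of a 1,4-cyclohexadiene by hydride abstraction from a doubly allylic CH2 with DDQ is driven by formation of the benzene ring, and aryl benzyl ethers and the chelated 5-OH should be inert at room temperature without light.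

**Step 10**
Reactants: 19 5,7-bis(benzyloxy)-2-[4-(benzyloxy)phenyl]-8-[4-(5-hydroxy-7-methoxy-4-oxo-4H-chromen-2-yl)phenoxy]-4H-chromen-4-one
Product: 20 5,7-dihydroxy-8-[4-(5-hydroxy-7-methoxy-4-oxo-4H-chromen-2-yl)phenoxy]-2-(4-hydroxyphenyl)-4H-chromen-4-one (CNP0424791.0)
Conditions: H2 (1 atm), 10% Pd/C, THF–MeOH, rt
Reagents that add atoms: none
Why: Catalytic hydrogenolysis should cleave the three aryl benzyl ethers while the diaryl ether, the methyl ether and the vinylogous-ester C2=C3 bonds of both chromones survive at 1 atm and room temperature.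

**Compound list**
1 | apigenin | O=c1cc(-c2ccc(O)cc2)oc2cc(O)cc(O)c12 | starting material
2 | 5,7-bis(benzyloxy)-2-[4-(benzyloxy)phenyl]-4H-chromen-4-one | O=c1cc(-c2ccc(OCc3ccccc3)cc2)oc2cc(OCc3ccccc3)cc(OCc3ccccc3)c12 | intermediate
3 | 5,7-bis(benzyloxy)-2-[4-(benzyloxy)phenyl]-8-iodo-4H-chromen-4-one | O=c1cc(-c2ccc(OCc3ccccc3)cc2)oc2c(I)c(OCc3ccccc3)cc(OCc3ccccc3)c12 | intermediate
4 | 5,7-bis(benzyloxy)-2-[4-(benzyloxy)phenyl]-8-(4,4,5,5-tetramethyl-1,3,2-dioxaborolan-2-yl)-4H-chromen-4-one (not isolated) | O=c1cc(-c2ccc(OCc3ccccc3)cc2)oc2c(B3OC(C)(C)C(C)(C)O3)c(OCc3ccccc3)cc(OCc3ccccc3)c12 | intermediate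
5 | 5,7-bis(benzyloxy)-2-[4-(benzyloxy)phenyl]-8-hydroxy-4H-chromen-4-one | O=c1cc(-c2ccc(OCc3ccccc3)cc2)oc2c(O)c(OCc3ccccc3)cc(OCc3ccccc3)c12 | intermediate
6 | 2-vinyloxirane (butadiene monoxide, racemic) | C=CC1CO1 | starting material
7 | rac-5,7-bis(benzyloxy)-2-[4-(benzyloxy)phenyl]-8-[(1-hydroxybut-3-en-2-yl)oxy]-4H-chromen-4-one | O=c1cc(-c2ccc(OCc3ccccc3)cc2)oc2c(OC(CO)C=C)c(OCc3ccccc3)cc(OCc3ccccc3)c12 | intermediate
8 | rac-2-{[5,7-bis(benzyloxy)-2-(4-benzyloxyphenyl)-4-oxo-4H-chromen-8-yl]oxy}but-3-en-1-yl 4-methylbenzenesulfonate (not isolated) | O=c1cc(-c2ccc(OCc3ccccc3)cc2)oc2c(OC(COS(=O)(=O)c3ccc(C)cc3)C=C)c(OCc3ccccc3)cc(OCc3ccccc3)c12 | intermediate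
9 | 5,7-bis(benzyloxy)-2-[4-(benzyloxy)phenyl]-8-(buta-1,3-dien-2-yloxy)-4H-chromen-4-one | C=CC(=C)Oc1c(OCc2ccccc2)cc(OCc2ccccc2)c2c(=O)cc(-c3ccc(OCc4ccccc4)cc3)oc12 | intermediate
10 | 1-(2,6-dihydroxy-4-methoxyphenyl)ethan-1-one | CC(=O)c1c(O)cc(OC)cc1O | starting material
11 | ethyl 2,2-diethoxyacetate | CCOC(OCC)C(=O)OCC | starting material
12 | 4,4-diethoxy-1-(2,6-dihydroxy-4-methoxyphenyl)butane-1,3-dione (not isolated) | CCOC(OCC)C(=O)CC(=O)c1c(O)cc(OC)cc1O | intermediate
13 | 2-(diethoxymethyl)-5-hydroxy-7-methoxy-4H-chromen-4-one (not isolated) | CCOC(OCC)c1cc(=O)c2c(O)cc(OC)cc2o1 | intermediate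
14 | 5-hydroxy-7-methoxy-4-oxo-4H-chromene-2-carbaldehyde | O=Cc1cc(=O)c2c(O)cc(OC)cc2o1 | intermediate
15 | 2-ethynyl-5-hydroxy-7-methoxy-4H-chromen-4-one | C#Cc1cc(=O)c2c(O)cc(OC)cc2o1 | intermediate
16 | chloro(methyl)aluminium 5-phenoxide of 15, chelated to the C4 carbonyl (not isolated) | C#Cc1cc(=O)c2c(O[Al](C)Cl)cc(OC)cc2o1 | intermediate
17 | chloro(methyl)aluminium 5-phenoxide chelate of cycloadduct 18 (not isolated) | COc1cc(O[Al](C)Cl)c2c(=O)cc(C3=CCC(Oc4c(OCc5ccccc5)cc(OCc5ccccc5)c5c(=O)cc(-c6ccc(OCc7ccccc7)cc6)oc45)=CC3)oc2c1 | intermediate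
18 | 5,7-bis(benzyloxy)-2-[4-(benzyloxy)phenyl]-8-{[4-(5-hydroxy-7-methoxy-4-oxo-4H-chromen-2-yl)cyclohexa-1,4-dien-1-yl]oxy}-4H-chromen-4-one | COc1cc(O)c2c(=O)cc(C3=CCC(Oc4c(OCc5ccccc5)cc(OCc5ccccc5)c5c(=O)cc(-c6ccc(OCc7ccccc7)cc6)oc45)=CC3)oc2c1 | intermediate
19 | 5,7-bis(benzyloxy)-2-[4-(benzyloxy)phenyl]-8-[4-(5-hydroxy-7-methoxy-4-oxo-4H-chromen-2-yl)phenoxy]-4H-chromen-4-one | COc1cc(O)c2c(=O)cc(-c3ccc(Oc4c(OCc5ccccc5)cc(OCc5ccccc5)c5c(=O)cc(-c6ccc(OCc7ccccc7)cc6)oc45)cc3)oc2c1 | intermediate
20 | 5,7-dihydroxy-8-[4-(5-hydroxy-7-methoxy-4-oxo-4H-chromen-2-yl)phenoxy]-2-(4-hydroxyphenyl)-4H-chromen-4-one | COc1cc(O)c2c(=O)cc(-c3ccc(Oc4c(O)cc(O)c5c(=O)cc(-c6ccc(O)cc6)oc45)cc3)oc2c1 | target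

**Count.** Total steps: 10. Longest linear sequence: 8 (steps 1–5, 8, 9, 10); steps 6–7 form the convergent branch.

**Steps most likely to fail**

Step 8. The vinylogous alkyne may prove too weak an acceptor even as its aluminium chelate. The enol-ether diene may oligomerise or hydrolyse before it is trapped, or the para orientation may erode. The fallback gives up the cycloaddition and uses known chemistry. It sets out from phenol 5 and acetophenone 10. Nucleophilic aromatic substitution of 5 on 4-fluorobenzaldehyde (K2CO3, DMF, 120 °C) should give 4-{[5,7-bis(benzyloxy)-2-(4-benzyloxyphenyl)-4-oxo-4H-chromen-8-yl]oxy}benzaldehyde F1. Claisen–Schmidt condensation of F1 with 10 (KOH, EtOH–THF, rt) should give the 2',6'-dihydroxychalcone F2. Iodine-catalysed oxidative cyclisation in DMSO (120 °C) should close the second chromone and return to the route at 19, before step 10.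

Step 4. The hindered phenoxide may attack the terminal allyl carbon and give the linear 4-aryloxybut-2-en-1-ol, or turnover may stall. The fallback replaces the π-allyl chemistry by a redox condensation and sets out from 5. Commercial but-3-ene-1,2-diol is silylated at the primary hydroxyl (TBSCl, imidazole) to rac-1-[(tert-butyldimethylsilyl)oxy]but-3-en-2-ol F3. Mitsunobu etherification of 5 with F3 (PPh3, DIAD, toluene, 0 °C → rt) should give the silyl ether of 7 F4. Desilylation (TBAF, AcOH, THF) returns to the route at 7.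

Step 7. Methanolic carbonate may open the pyrone ring of the aldehyde or add methanol across the newly formed ethynyl pyrone. The fallback brings the alkyne in already formed and silyl-protected, and sets out from 10. Commercial 3-(triisopropylsilyl)propiolic acid is converted with oxalyl chloride into 3-(triisopropylsilyl)propioloyl chloride F5. Acylation of the LiHMDS-derived polyanion of 10 with F5 (THF, −78 °C) should give 1-(2,6-dihydroxy-4-methoxyphenyl)-5-(triisopropylsilyl)pent-4-yne-1,3-dione F6. Acid cyclodehydration (H2SO4 cat., AcOH, 60 °C) should give 5-hydroxy-7-methoxy-2-[(triisopropylsilyl)ethynyl]-4H-chromen-4-one F7. Buffered fluoride (TBAF, AcOH, THF, 0 °C) returns to the route at 15.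

**Further compounds**
F1 | step 8 | 4-{[5,7-bis(benzyloxy)-2-(4-benzyloxyphenyl)-4-oxo-4H-chromen-8-yl]oxy}benzaldehyde | O=Cc1ccc(Oc2c(OCc3ccccc3)cc(OCc3ccccc3)c3c(=O)cc(-c4ccc(OCc5ccccc5)cc4)oc23)cc1
F2 | step 8 | (E)-3-(4-{[5,7-bis(benzyloxy)-2-(4-benzyloxyphenyl)-4-oxo-4H-chromen-8-yl]oxy}phenyl)-1-(2,6-dihydroxy-4-methoxyphenyl)prop-2-en-1-one | COc1cc(O)c(C(=O)/C=C/c2ccc(Oc3c(OCc4ccccc4)cc(OCc4ccccc4)c4c(=O)cc(-c5ccc(OCc6ccccc6)cc5)oc34)cc2)c(O)c1
F3 | step 4 | rac-1-[(tert-butyldimethylsilyl)oxy]but-3-en-2-ol | C=CC(O)CO[Si](C)(C)C(C)(C)C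
F4 | step 4 | rac-5,7-bis(benzyloxy)-2-[4-(benzyloxy)phenyl]-8-({1-[(tert-butyldimethylsilyl)oxy]but-3-en-2-yl}oxy)-4H-chromen-4-one | O=c1cc(-c2ccc(OCc3ccccc3)cc2)oc2c(OC(CO[Si](C)(C)C(C)(C)C)C=C)c(OCc3ccccc3)cc(OCc3ccccc3)c12
F5 | step 7 | 3-(triisopropylsilyl)propioloyl chloride | CC(C)[Si](C#CC(=O)Cl)(C(C)C)C(C)C
F6 | step 7 | 1-(2,6-dihydroxy-4-methoxyphenyl)-5-(triisopropylsilyl)pent-4-yne-1,3-dione | COc1cc(O)c(C(=O)CC(=O)C#C[Si](C(C)C)(C(C)C)C(C)C)c(O)c1
F7 | step 7 | 5-hydroxy-7-methoxy-2-[(triisopropylsilyl)ethynyl]-4H-chromen-4-one | COc1cc(O)c2c(=O)cc(C#C[Si](C(C)C)(C(C)C)C(C)C)oc2c1
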